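## Structural features

The target is a germacranolide of the heliangolide type: a ten-membered carbocycle (C1–C10) trans-fused at C6/C7 to an α-methylene-γ-butyrolactone (C11, C12, C13). The ring carries a trans, trisubstituted 1,10-epoxide (1R,10R, methyl on C10), a secondary allylic alcohol at C3 (S) and a Z trisubstituted C4=C5 bond between the C3 carbinol and the lactone carbinol C6. C6 (R), C7 (R) and C8 (R) form a contiguous O–C–O triad; the C8 oxygen is cis to C11 and carries an (E)-2-(acyloxymethyl)but-2-enoate whose acyl group is an (E)-2-(acetoxymethyl)-4-hydroxybut-2-enoate. Fragile groups are the exocyclic enoate of the lactone (Michael acceptor), the epoxide (acid, transannular attack by C4=C5), the 8-O-acyl group next to the lactone (acyl shift, relactonisation to C8), the two allylic ester linkages of the side chain (SN2′ with nucleophilic amines and phosphines) and the primary acetate. The real difficulty is a medium ring with one E and one Z trisubstituted unit in fixed positions, combined with six stereocentres of which three are contiguous. The route exploits the segment C10=C1–C2–C3(O)–C4=C5: with C3 as a silyl enol ether it is the open form of a ring A cyclohexa-1,3-diene. Cleaving the C5–C10 bond of a cis-fused eudesmanolide therefore gives the ten-membered ring and both trisubstituted alkenes at once, after C6, C7 and C8 have been set on a rigid six-membered ring B.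

## Logic of the disconnections

50 ⇒ 49. The two C–O bonds of the oxirane are cut first, because the epoxide is the group least tolerant of fluoride, acid, borane and base. This leaves a 1(10),4-diene in which C1=C10 is the only electron-rich alkene. The forward step must choose C1=C10 over C4=C5 and the enoates, and the outer face of that alkene.

49 ⇒ 48 ⇒ 47. The O–Si bond of the side chain and then the C3–H bond are cut, which leads back to a C3 ketone. Keeping C3 as a ketone until after acylation of C8 removes the need to tell two secondary hydroxyls apart. The forward reduction must be 1,2-selective and set 3S under reagent control.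

47 ⇒ 32 + 45. The C8 O–acyl bond is cut. This is the most convergent cut and keeps the base-sensitive diester away from all enolate chemistry. The forward acylation must be mild enough for a β,γ-unsaturated enone and a hydroxyl next to a lactone.

45 ⇒ 43 ⇒ 39 + 42; 39 ⇒ 37 ⇒ 35 ⇒ 33 + 34; 42 ⇒ 41 ⇒ 33 + 40. The inner ester is cut at the CH2–O bond (carboxylate alkylation) and each half goes back to an acrylate–aldehyde adduct. Both E trisubstituted enoates then arise from thermodynamically controlled allylic transpositions. The forward steps need an ester that can be cleaved beside an acetate and a silyl ether.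

32 ⇒ 31 ⇒ 30. O–Si bonds at C8 and at the C3 enol ether are cut. The enol ether hydrolysis removes the conjugated triene as soon as it is formed. It must protonate C2, not C10.

30 ⇒ 29. The C5–C10 bond is re-formed. This turns a ten-membered triene into a cis-fused bicycle whose stereocentres sit on a chair, a large gain in simplicity. The forward step must take the conrotatory sense that turns C6 inward and C9 outward.

29 ⇒ 27 ⇒ 26 ⇒ 24. The C11=C13 bond, the enol O–Si bond and the C1=C2 bond are removed in turn. The methylene is introduced here because the lactone α-hydrogen is the only acidic C–H of 27. The forward elimination must go to C13, not to C7.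

24 ⇒ 22 ⇒ 21 ⇒ 20 ⇒ 18 ⇒ 17. The lactone C12–O6 bond, the C4–H/C5–H pair, the C6–O bond and the C12–O bond are cut. All four come from one enone, whose dienol ether serves both as a ketone mask for hydroboration and as the site of γ-oxidation. The forward steps must give 6α-OH and 5α-H.

17 ⇒ 15 ⇒ 14 ⇒ 13 ⇒ 12 ⇒ 11. The C4=C5 bond (aldol condensation) and the C8–H bond (ketone reduction) are cut. The C5 oxygen of 11 is only a control element, and the C8 ketone allows the hindered 8β-alcohol to be made by hydride attack from the open face.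

11 ⇒ 5 + 8; 8 ⇒ 6. The C10–C1 bond is cut (conjugate addition), which gives a monocyclic enone and a three-carbon ketone equivalent made from pent-1-en-3-one. The forward step must build the quaternary centre anti to the neighbouring silyloxy group.

5 ⇒ 4 ⇒ 3 ⇒ 2 ⇒ 1. The C8 carbonyl oxygen (allylic oxidation), the silyl group and the transposed allylic alcohol (epoxy ketone) are removed. The sequence ends at carvone, which supplies C7 with its side chain.

## Other disconnections considered

Alternative 1: The cut is C5–C6 together with the lactone C12–O bond. In the forward step the iodo aldehyde ester A1 is treated with CrCl2 and catalytic NiCl2; the C5 alkenylchromium adds to the C6 aldehyde and the alkoxide lactonises onto the methyl ester to give A2.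
- In favour: the 4Z geometry is fixed in the alkenyl iodide and carried over with retention. The epoxide and the C3 and C8 carbinols are set earlier by reagent-controlled reactions. C11 is unsubstituted, so the methylene can be added by aminomethylation and elimination with no risk of an endocyclic alkene. On these three points it is the better plan.
- Against: the ten-membered ring and the C6 stereocentre are made in the same event. The aldehyde is flanked by an epimerisable C7 with a β-alkoxy group, so elimination and epimerisation threaten. The epoxide must survive stoichiometric chromium salts and chloride.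
- Comparison: this is a polar addition at high dilution, against a unimolecular pericyclic opening that needs no dilution. The chosen plan has C6–C8 fixed on a chair before the medium ring exists. Step economy should be about equal, since A1 needs several asymmetric steps of its own.

Alternative 2: The cut is C3–C4. In the forward step A3, which already holds the lactone, C6, C7 and C8, is closed with CrCl2 and catalytic NiCl2; the C4 alkenylchromium adds to the C3 aldehyde to give A4.
- In favour: both alkene geometries are made by open-chain chemistry, which is equal to or better than photochemical control. The C3 carbinol is formed directly, which saves the hydrolysis and reduction steps of the chosen plan and is better in step economy at that point.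
- Against: C3 is set under substrate control during a medium-ring closure, where the chosen plan uses a catalyst-controlled ketone reduction. The aldehyde of A3 is β,γ-unsaturated and prone to conjugation. The alkenyl iodide sits next to the allylic lactone oxygen, which low-valent nickel can ionise.
- Comparison: equal on the epoxidation endgame and on overall length; better on E/Z security; weaker on C3 and on the ring-closing event itself.

Alternative 3: The cut is C8–C9, with C6–C1 re-formed. In the forward step the potassium alkoxide of A5 undergoes an anionic oxy-Cope shift to A6.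
- In favour: A5 is one alkenylmetal addition away from a ketone of the kind of 5, so the early steps coincide. A chair transition state should give 1(10)E and transfer chirality to C8, and 4Z is inherited from the cyclohexene. In the predictability of alkene geometry it is equal to or better than the photochemical step, and it reaches the ten-membered ring in far fewer steps.
- Against: A6 has a C6 ketone and no C7 substituent. The lactone carbons must be attached at C7, C6 reduced and the C8 silicon oxidised, all on a flexible ring that holds two trisubstituted alkenes.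
- Comparison: the chosen plan is longer before ring formation but handles C6, C7 and C8 on a chair; Alternative 3 is shorter to the macrocycle and weaker afterwards.

Key step: step 20

## Remarks on the chemistry (settled points and assumptions)

- **Numbering and descriptors.** Eudesmane/germacrane numbering is used from 5 onwards (carbonyl carbon of 5 = C8, then C9, C10 with its methyl, C5 with the silyloxy group, C6, C7 with the isopropenyl group). β is the face of the C7 side chain. "10-epi" means a 10α-methyl group.
- **Ring fusion of the photochemical substrate.** The diene is made as the 5α-H,10α-CH3 cis-fused diastereomer. The trans-lactone allows only the ring B chair with O6 and C11 equatorial. In that chair the 5α,10α isomer carries C6 pseudo-axial and C9 pseudo-equatorial on ring A, which is the arrangement that should turn C6 inward (4Z) and C9 outward (1(10)E). The 5β-H,10β-CH3 isomer, locked by the same lactone, has these roles exchanged and should give the 1(10)Z,4E triene.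
- **Descriptor of the triene.** The silyloxytriene 30 is (1(10)E,2E,4Z) by the sequence rule, because the silyloxy group outranks C4 at C3. The C2=C3 bond is nevertheless cis within the ring.
- **Starting enantiomer.** Because the ketone is transposed in step 2, (S)-(+)-carvone is the enantiomer that supplies the required C7 configuration.
- **Assumption on C11.** Hydroboration in step 13 should give both C11 epimers; they are carried together (11RS) because C11 becomes trigonal in step 19.
- **Order of events.** The exocyclic methylene is introduced before the ring opening and C3 stays a ketone until C8 is acylated, so no protecting group is needed at C3.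

## Steps

Step 1
Reactants: 1 (S)-(+)-carvone
Product: 2 (1S,4S,6S)-1-methyl-4-(prop-1-en-2-yl)-7-oxabicyclo[4.1.0]heptan-2-one
Conditions: 30% H2O2, NaOH (cat.), MeOH, 0 °C
Reagents that add atoms: hydrogen peroxide, OO
Why: Nucleophilic epoxidation of the enone; hydroperoxide should add to the β-carbon anti to the isopropenyl group, so the oxirane is trans to it.

Step 2
Reactants: 2 carvone epoxide
Product: 3 (1S,5R)-2-methyl-5-(prop-1-en-2-yl)cyclohex-2-en-1-ol (trans-carveol)
Conditions: N2H4·H2O, AcOH (cat.), MeOH, 0 → 25 °C
Reagents that add atoms: none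
Why: Wharton transposition; the epoxy hydrazone loses N2 to give the allylic alcohol, and the carbinol keeps the configuration of the epoxide C–O bond, so the hydroxyl is trans to the isopropenyl group.

Step 3
Reactants: 3 trans-carveol
Product: 4 triethyl{[(1S,5R)-2-methyl-5-(prop-1-en-2-yl)cyclohex-2-en-1-yl]oxy}silane
Conditions: TESCl, imidazole, CH2Cl2, 0 °C
Reagents that add atoms: chlorotriethylsilane, CC[Si](Cl)(CC)CC
Why: Standard silylation; a silyl ether is needed because an acyloxy group at this position would be lost reductively in step 6.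

Step 4
Reactants: 4 silyl ether
Product: 5 (4S,6R)-3-methyl-6-(prop-1-en-2-yl)-4-(triethylsilyloxy)cyclohex-2-en-1-one
Conditions: CrO3, 3,5-dimethylpyrazole, CH2Cl2, −20 °C
Reagents that add atoms: chromium trioxide, O=[Cr](=O)=O
Why: Allylic oxidation of the ring CH2 next to the less substituted alkene carbon, as in the conversion of 1-methylcyclohexene-type alkenes into 3-methylcyclohexenones; the conditions are non-basic, so the centre next to the new carbonyl should not epimerise.

Step 5
Reactants: 6 pent-1-en-3-one
Product: 8 2-(2-bromoethyl)-2-ethyl-1,3-dioxolane, via 1-bromopentan-3-one 7 (not isolated)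
Conditions: HBr (g), CH2Cl2, 0 °C; then ethane-1,2-diol, TsOH (cat.), benzene, reflux (−H2O)
Reagents that add atoms: hydrogen bromide, Br; ethane-1,2-diol, OCCO
Why: Conjugate addition of HBr followed by ketalisation gives the masked 3-oxopentyl bromide.

Step 6
Reactants: 5 enone; 8 bromo ketal
Product: 11 (2R,4S,5S)-5-[2-(2-ethyl-1,3-dioxolan-2-yl)ethyl]-5-methyl-2-(prop-1-en-2-yl)-4-(triethylsilyloxy)cyclohexan-1-one, via Grignard reagent 9 (not isolated), via silyl enol ether 10 (not isolated)
Conditions: 8, Mg, THF, 25 °C; then 5, CuBr·SMe2 (10 mol%), TMSCl, THF, −78 → −40 °C; then 10% aq. citric acid, 0 °C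
Reagents that add atoms: none
Why: Copper-catalysed, silyl-chloride-accelerated conjugate addition of a Grignard reagent to a β,β-disubstituted enone creates the C10 quaternary centre. The neighbouring silyloxy group should sit pseudo-axial (allylic strain with the C10 methyl) and shield the α face, so the chain enters β. Mild acidic hydrolysis of the enol ether avoids epimerisation at C7.

Step 7
Reactants: 11 ketone
Product: 12 (1R,2R,4S,5S)-5-[2-(2-ethyl-1,3-dioxolan-2-yl)ethyl]-5-methyl-2-(prop-1-en-2-yl)-4-(triethylsilyloxy)cyclohexan-1-ol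
Conditions: L-Selectride, THF, −78 °C; aq. NH4Cl
Reagents that add atoms: none
Why: A bulky hydride should attack the C8 ketone from the α face, away from the β side chain on C10, and give the 8β-alcohol cis to the isopropenyl group (the usual outcome for 2-substituted cyclohexanones).

Step 8
Reactants: 12 alcohol
Product: 13 tert-butyl{[(1R,2R,4S,5S)-5-[2-(2-ethyl-1,3-dioxolan-2-yl)ethyl]-5-methyl-2-(prop-1-en-2-yl)-4-(triethylsilyloxy)cyclohexyl]oxy}dimethylsilane
Conditions: TBSOTf, 2,6-lutidine, CH2Cl2, −78 → 0 °C
Reagents that add atoms: tert-butyldimethylsilyl triflate, CC(C)(C)[Si](C)(C)OS(=O)(=O)C(F)(F)F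
Why: Silylation of a hindered secondary alcohol; ketone ketals tolerate these conditions.

Step 9
Reactants: 13 bis-silyl ether
Product: 14 (1S,2S,4R,5R)-4-(tert-butyldimethylsilyloxy)-2-[2-(2-ethyl-1,3-dioxolan-2-yl)ethyl]-2-methyl-5-(prop-1-en-2-yl)cyclohexan-1-ol
Conditions: PPTS (cat.), MeOH, 0 → 25 °C
Reagents that add atoms: none
Why: Mild acidic methanolysis should remove the secondary triethylsilyl ether and leave the secondary tert-butyldimethylsilyl ether.

Step 10
Reactants: 14 alcohol
Product: 15 (2S,4R,5R)-4-(tert-butyldimethylsilyloxy)-2-[2-(2-ethyl-1,3-dioxolan-2-yl)ethyl]-2-methyl-5-(prop-1-en-2-yl)cyclohexan-1-one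
Conditions: Dess–Martin periodinane, NaHCO3, CH2Cl2, 25 °C
Reagents that add atoms: none
Why: Neutral oxidation of the C5 carbinol; its stereocentre has done its work as a control element.

Step 11
Reactants: 15 keto ketal
Product: 17 8β-(tert-butyldimethylsilyloxy)-10-epi-eudesma-4,11-dien-3-one (7β-isopropenyl, 10α-methyl), via diketone 16 (not isolated)
Conditions: PPTS, acetone/H2O, 55 °C; then KOH, MeOH, 50 °C
Reagents that add atoms: water, O
Why: Ketal hydrolysis and then intramolecular aldol condensation of the 1,5-diketone (the second stage of a Robinson annulation) close ring A as the conjugated enone. C7 and C8 are not α to a carbonyl at this stage and should not epimerise.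

Step 12
Reactants: 17 enone
Product: 18 3,8β-bis(tert-butyldimethylsilyloxy)-10-epi-eudesma-3,5,11-triene
Conditions: TBSOTf, Et3N, CH2Cl2, 0 → 25 °C
Reagents that add atoms: tert-butyldimethylsilyl triflate, CC(C)(C)[Si](C)(C)OS(=O)(=O)C(F)(F)F
Why: Reversible soft enolisation of a 4-methyl-Δ4-3-ketone should give the extended (3,5-diene) silyl enol ether, which masks the ketone and activates C6.

Step 13
Reactants: 18 dienol ether
Product: 20 3,8β-bis(tert-butyldimethylsilyloxy)-10-epi-eudesma-3,5-dien-12-ol (11RS), via B-alkyl-9-BBN adduct 19 (not isolated)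
Conditions: 9-BBN, THF, 0 → 25 °C; then 30% H2O2, pH 8 buffer, 0 °C
Reagents that add atoms: hydrogen peroxide, OO
Why: 9-BBN hydroborates the 1,1-disubstituted isopropenyl alkene much faster than the substituted dienol ether, and no ketone is exposed. C11 is formed as a mixture, which is inconsequential.

Step 14
Reactants: 20 dienol ether alcohol
Product: 21 8β-(tert-butyldimethylsilyloxy)-6α,12-dihydroxy-10-epi-eudesm-4-en-3-one (11RS)
Conditions: mCPBA (1.05 equiv), NaHCO3, CH2Cl2, −20 °C
Reagents that add atoms: 3-chloroperbenzoic acid, OOC(=O)c1cccc(Cl)c1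
Why: Vinylogous Rubottom oxidation; the peracid attacks the terminal C5=C6 bond of the dienol ether and the silyl group is lost as silanol. Axial attack at C6 anti to the axial C7 side chain should give the 6α-alcohol, the counterpart of the 6β-hydroxylation of steroidal 3,5-dienol ethers.

Step 15
Reactants: 21 hydroxy enone
Product: 22 8β-(tert-butyldimethylsilyloxy)-6α,12-dihydroxy-4αH,5αH-10-epi-eudesman-3-one (rings A/B cis; 11RS)
Conditions: H2 (3 atm), Pd/C, pyridine, 25 °C
Reagents that add atoms: none
Why: Hydrogenation of 10-methyl-Δ4-3-octalones in basic media should give the cis-fused ketone (hydrogen on the face of the angular methyl), and the 6α-hydroxyl on the same face should anchor the substrate to the catalyst. Pyridine also suppresses hydrogenolysis of the allylic C6–O bond.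

Step 16
Reactants: 22 keto diol
Product: 24 8β-(tert-butyldimethylsilyloxy)-3-oxo-4αH,5αH-10-epi-eudesman-6α,12-olide (11RS), via lactol 23 (not isolated)
Conditions: TEMPO (cat.), PhI(OAc)2, CH2Cl2, 25 °C
Reagents that add atoms: none
Why: Oxoammonium oxidation takes the primary alcohol to the aldehyde, which is trapped by the 6α-hydroxyl as a lactol and oxidised to the trans-fused lactone. The saturated cis-decalin can flip into the chair that holds O6 and C11 equatorial, which the enone 21 could not.

Step 17
Reactants: 24 keto lactone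
Product: 26 8β-(tert-butyldimethylsilyloxy)-3-oxo-4αH,5αH-10-epi-eudesm-1-en-6α,12-olide (11RS), via trimethylsilyl enol ether 25 (not isolated)
Conditions: LDA (1.1 equiv), TMSCl, THF, −78 °C; then Pd(OAc)2, MeCN, 25 °C
Reagents that add atoms: none
Why: Saegusa–Ito dehydrogenation; kinetic deprotonation takes place at the C2 methylene and not at the C4 methine, and the ketone is far more acidic than the lactone. Divalent palladium then converts the enol ether into the Δ1-enone.

Step 18
Reactants: 26 enone
Product: 27 8β-(tert-butyldimethylsilyloxy)-3-(triethylsilyloxy)-5αH-10-epi-eudesma-1,3-dien-6α,12-olide (11RS)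
Conditions: TESOTf, Et3N, CH2Cl2, −78 → 0 °C
Reagents that add atoms: triethylsilyl triflate, CC[Si](CC)(CC)OS(=O)(=O)C(F)(F)F
Why: The only enolisable α-hydrogen of the enone is at C4, so soft enolisation can give only the homoannular 1,3-diene.

Step 19
Reactants: 27 dienol ether lactone
Product: 29 8β-(tert-butyldimethylsilyloxy)-3-(triethylsilyloxy)-5αH-10-epi-eudesma-1,3,11(13)-trien-6α,12-olide, via α-bromo lactone 28 (not isolated)
Conditions: LDA, THF, −78 °C; BrCCl2CCl2Br, −78 °C; then DBU, toluene, 60 °C
Reagents that add atoms: none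
Why: The lactone α-hydrogen is the only acidic C–H of 27. Its enolate should be brominated on the α face, because the β face is blocked by the axial 8β-silyloxy group. Base-induced anti elimination of the 11α-bromide cannot reach H7 (syn to bromine) and should give only the exocyclic methylene.

Step 20
Reactants: 29 cis-fused silyloxy diene
Product: 30 (1(10)E,2E,4Z)-8β-(tert-butyldimethylsilyloxy)-3-(triethylsilyloxy)germacra-1(10),2,4,11(13)-tetraen-6α,12-olide
Conditions: hν (300 nm, Pyrex), degassed Et2O, −78 °C, partial conversion; solution used cold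
Reagents that add atoms: none
Why: Excitation of the diene leads to conrotatory 6π electrocyclic opening, in which the C5–C10 σ bond becomes part of the C4=C5 and C1=C10 π bonds. The closest known reaction type is the photochemical opening of ring A 1,3-dienes of trans-fused eudesmanolides to cyclodecatrienes, and of provitamin D-type dienes. No ring is closed by bond formation: the ten-membered ring is the perimeter of the bicycle, set free when the transannular bond breaks. No stereocentre is formed; C5 and C10 become trigonal. The step needs the conrotatory sense that turns C6 inward (4Z) and C9 outward (1(10)E). This should be secured by the trans-lactone, which fixes ring B in one chair and so fixes the helicity of the diene; the opening should continue that helical twist, sending the pseudo-axial C6 inward and the pseudo-equatorial C9 outward. The central C2=C3 bond stays cis in the ring. Low temperature, long-wavelength light and partial conversion limit re-excitation and thermal re-closure of the triene.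

Step 21
Reactants: 30 silyloxy triene
Product: 31 (1(10)E,4Z)-8β-(tert-butyldimethylsilyloxy)-3-oxogermacra-1(10),4,11(13)-trien-6α,12-olide
Conditions: TBAF, AcOH (1:1), THF, −78 → −20 °C
Reagents that add atoms: none
Why: Buffered fluoride cleaves the silyl enol ether much faster than the alkyl silyl ether. Kinetic protonation of the dienolate at C2 gives the ketone conjugated with C4=C5 and leaves C1=C10 in place; this removes the thermally labile triene.

Step 22
Reactants: 31 silyl ether
Product: 32 (1(10)E,4Z)-8β-hydroxy-3-oxogermacra-1(10),4,11(13)-trien-6α,12-olide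
Conditions: HF·pyridine, pyridine, THF, 0 → 25 °C
Reagents that add atoms: none
Why: Buffered HF removes the secondary silyl ether without base, so the 8β-alkoxide that could attack the lactone carbonyl is never formed.

Step 23
Reactants: 33 tert-butyl acrylate; 34 (tert-butyldimethylsilyloxy)acetaldehyde
Product: 35 tert-butyl 4-(tert-butyldimethylsilyloxy)-3-hydroxy-2-methylidenebutanoate (racemic)
Conditions: DABCO, dioxane/H2O, 25 °C
Reagents that add atoms: none
Why: Morita–Baylis–Hillman reaction; α-alkoxy aldehydes are good acceptors, and the carbinol centre is removed in the next step.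

Step 24
Reactants: 35 adduct
Product: 37 tert-butyl (E)-2-(acetoxymethyl)-4-(tert-butyldimethylsilyloxy)but-2-enoate, via secondary acetate 36 (not isolated)
Conditions: Ac2O, Et3N, DMAP (cat.), CH2Cl2, 0 °C; then DABCO (cat.), THF, 60 °C
Reagents that add atoms: acetic anhydride, CC(=O)OC(C)=O
Why: Acetylation followed by amine-catalysed 1,3-acetoxy shift (two SN2′ events) should give the thermodynamic trisubstituted enoate with the β-substituent trans to the ester, i.e. E.

Step 25
Reactants: 37 tert-butyl ester
Product: 39 (E)-2-(acetoxymethyl)-4-(tert-butyldimethylsilyloxy)but-2-enoic acid, via trimethylsilyl ester 38 (not isolated)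
Conditions: TMSOTf, 2,6-lutidine, CH2Cl2, 0 °C; aq. citric acid
Reagents that add atoms: none
Why: Silyl triflate-induced loss of isobutene cleaves the tert-butyl ester without touching the acetate or the primary silyl ether.

Step 26
Reactants: 33 tert-butyl acrylate; 40 acetaldehyde
Product: 41 tert-butyl 3-hydroxy-2-methylidenebutanoate (racemic)
Conditions: DABCO, neat, 25 °C
Reagents that add atoms: none
Why: Morita–Baylis–Hillman reaction of a simple aldehyde.

Step 27
Reactants: 41 adduct
Product: 42 tert-butyl (Z)-2-(bromomethyl)but-2-enoate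
Conditions: NBS, Me2S, CH2Cl2, 0 → 25 °C
Reagents that add atoms: N-bromosuccinimide, BrN1C(=O)CCC1=O
Why: Activation of the hydroxyl as an alkoxysulfonium ion and SN2′ delivery of bromide give the rearranged primary bromide with the methyl trans to the ester.

Step 28
Reactants: 39 acid; 42 allylic bromide
Product: 43 tert-butyl (E)-2-({[(E)-2-(acetoxymethyl)-4-(tert-butyldimethylsilyloxy)but-2-enoyl]oxy}methyl)but-2-enoate
Conditions: Cs2CO3, DMF, 0 → 25 °C
Reagents that add atoms: none
Why: Carboxylate alkylation at the primary allylic carbon forms the inner ester without an activated acyl intermediate; the trisubstituted (conjugated) isomer is also the thermodynamic one.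

Step 29
Reactants: 43 tert-butyl ester
Product: 45 (E)-2-({[(E)-2-(acetoxymethyl)-4-(tert-butyldimethylsilyloxy)but-2-enoyl]oxy}methyl)but-2-enoic acid, via trimethylsilyl ester 44 (not isolated)
Conditions: TMSOTf, 2,6-lutidine, CH2Cl2, 0 °C; aq. citric acid
Reagents that add atoms: none
Why: Same non-hydrolytic cleavage as in step 25; both ester links and the acetate stay intact.

Step 30
Reactants: 32 8β-hydroxy enone; 45 side-chain acid
Product: 47 (1(10)E,4Z)-8β-[(E)-2-({[(E)-2-(acetoxymethyl)-4-(tert-butyldimethylsilyloxy)but-2-enoyl]oxy}methyl)but-2-enoyloxy]-3-oxogermacra-1(10),4,11(13)-trien-6α,12-olide, via acid chloride 46 (not isolated)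
Conditions: 45, 1-chloro-N,N,2-trimethylprop-1-en-1-amine, CH2Cl2, 0 °C; then 32, pyridine, DMAP (cat.), CH2Cl2, −20 → 0 °C
Reagents that add atoms: none
Why: The acid chloride is formed under neutral conditions and acylates the hindered 8β-hydroxyl with a weak base only; this limits isomerisation of the β,γ-unsaturated ketone and SN2′ attack on the allylic esters.

Step 31
Reactants: 47 enone ester
Product: 48 (3S)-alcohol: (1(10)E,4Z)-8β-acyloxy-3β-hydroxygermacra-1(10),4,11(13)-trien-6α,12-olide (acyl as in 47)
Conditions: (R)-2-methyl-CBS-oxazaborolidine, catecholborane, toluene, −78 °C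
Reagents that add atoms: none
Why: Corey–Bakshi–Shibata reduction; the α-methyl alkenyl side of the ketone acts as the large group and C2H2 as the small one, so the (R)-catalyst should deliver hydride to give 3S. Catecholborane at low temperature does not reduce esters or the methylene lactone.

Step 32
Reactants: 48 silyl ether
Product: 49 (1(10)E,4Z)-8β-[(E)-2-({[(E)-2-(acetoxymethyl)-4-hydroxybut-2-enoyl]oxy}methyl)but-2-enoyloxy]-3β-hydroxygermacra-1(10),4,11(13)-trien-6α,12-olide
Conditions: HF·pyridine, pyridine, THF, 0 °C
Reagents that add atoms: none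
Why: A primary allylic silyl ether is cleaved quickly by buffered HF; doing this before the epoxidation keeps the epoxide away from fluoride and acid.

Step 33
Reactants: 49 diene diol
Product: 50 target, (1R,3S,6R,7R,8R,10R)-1β,10α-epoxy-3β-hydroxy-8β-acyloxygermacra-4(Z),11(13)-dien-6α,12-olide
Conditions: mCPBA (1.05 equiv), NaHCO3, CH2Cl2, −20 → 0 °C
Reagents that add atoms: 3-chloroperbenzoic acid, OOC(=O)c1cccc(Cl)c1
Why: Prilezhaev epoxidation; C1=C10 is the only electron-rich alkene (C4=C5 carries two allylic oxygens, the others are conjugated with carbonyls). Peripheral attack on the outer face of the E alkene, in the ring conformer with C14 on the β side, should give the 1β,10α-epoxide.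

## Compound list

1 | (S)-(+)-carvone | CC1=CC[C@@H](CC1=O)C(C)=C | starting material
2 | (1S,4S,6S)-1-methyl-4-(prop-1-en-2-yl)-7-oxabicyclo[4.1.0]heptan-2-one | C[C@]12O[C@H]1C[C@@H](CC2=O)C(C)=C | intermediate
3 | (1S,5R)-2-methyl-5-(prop-1-en-2-yl)cyclohex-2-en-1-ol | O[C@H]1C[C@@H](CC=C1C)C(C)=C | intermediate
4 | triethylsilyl ether of 3 | CC[Si](CC)(CC)O[C@H]1C[C@@H](CC=C1C)C(C)=C | intermediate
5 | (4S,6R)-3-methyl-6-(prop-1-en-2-yl)-4-(triethylsilyloxy)cyclohex-2-en-1-one | CC[Si](CC)(CC)O[C@H]1C[C@@H](C(=O)C=C1C)C(C)=C | intermediate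
6 | pent-1-en-3-one | CCC(=O)C=C | starting material
7 | 1-bromopentan-3-one | CCC(=O)CCBr | intermediate
8 | 2-(2-bromoethyl)-2-ethyl-1,3-dioxolane | CCC1(CCBr)OCCO1 | intermediate
9 | [2-(2-ethyl-1,3-dioxolan-2-yl)ethyl]magnesium bromide | CCC1(CC[Mg]Br)OCCO1 | intermediate
10 | trimethylsilyl enol ether of 11 (C8=C9) | CC[Si](CC)(CC)O[C@H]1C[C@H](C(C)=C)C(O[Si](C)(C)C)=C[C@]1(C)CCC2(CC)OCCO2 | intermediate
11 | (2R,4S,5S)-5-[2-(2-ethyl-1,3-dioxolan-2-yl)ethyl]-5-methyl-2-(prop-1-en-2-yl)-4-(triethylsilyloxy)cyclohexan-1-one | CC[Si](CC)(CC)O[C@H]1C[C@H](C(C)=C)C(=O)C[C@]1(C)CCC2(CC)OCCO2 | intermediate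
12 | (1R,2R,4S,5S)-alcohol from 11 (8β-OH) | CC[Si](CC)(CC)O[C@H]1C[C@H](C(C)=C)[C@H](O)C[C@]1(C)CCC2(CC)OCCO2 | intermediate
13 | tert-butyldimethylsilyl ether of 12 | CC[Si](CC)(CC)O[C@H]1C[C@H](C(C)=C)[C@H](O[Si](C)(C)C(C)(C)C)C[C@]1(C)CCC2(CC)OCCO2 | intermediate
14 | (1S,2S,4R,5R)-4-(tert-butyldimethylsilyloxy)-2-[2-(2-ethyl-1,3-dioxolan-2-yl)ethyl]-2-methyl-5-(prop-1-en-2-yl)cyclohexan-1-ol | O[C@H]1C[C@H](C(C)=C)[C@H](O[Si](C)(C)C(C)(C)C)C[C@]1(C)CCC2(CC)OCCO2 | intermediate
15 | (2S,4R,5R)-ketone from 14 | O=C1C[C@H](C(C)=C)[C@H](O[Si](C)(C)C(C)(C)C)C[C@]1(C)CCC2(CC)OCCO2 | intermediate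
16 | (2S,4R,5R)-4-(tert-butyldimethylsilyloxy)-2-methyl-2-(3-oxopentyl)-5-(prop-1-en-2-yl)cyclohexan-1-one | O=C1C[C@H](C(C)=C)[C@H](O[Si](C)(C)C(C)(C)C)C[C@]1(C)CCC(=O)CC | intermediate
17 | 8β-(tert-butyldimethylsilyloxy)-10-epi-eudesma-4,11-dien-3-one | CC1=C2C[C@H](C(C)=C)[C@H](O[Si](C)(C)C(C)(C)C)C[C@]2(C)CCC1=O | intermediate
18 | 3,8β-bis(tert-butyldimethylsilyloxy)-10-epi-eudesma-3,5,11-triene | CC1=C(O[Si](C)(C)C(C)(C)C)CC[C@@]2(C)C[C@@H](O[Si](C)(C)C(C)(C)C)[C@@H](C(C)=C)C=C12 | intermediate
19 | B-alkyl-9-borabicyclo[3.3.1]nonane adduct of 18 at C12 (11RS) | CC1=C(O[Si](C)(C)C(C)(C)C)CC[C@@]2(C)C[C@@H](O[Si](C)(C)C(C)(C)C)[C@@H](C(C)CB3C4CCCC3CCC4)C=C12 | intermediate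
20 | 3,8β-bis(tert-butyldimethylsilyloxy)-10-epi-eudesma-3,5-dien-12-ol (11RS) | CC1=C(O[Si](C)(C)C(C)(C)C)CC[C@@]2(C)C[C@@H](O[Si](C)(C)C(C)(C)C)[C@@H](C(C)CO)C=C12 | intermediate
21 | 8β-(tert-butyldimethylsilyloxy)-6α,12-dihydroxy-10-epi-eudesm-4-en-3-one (11RS) | CC1=C2[C@@H](O)[C@H](C(C)CO)[C@H](O[Si](C)(C)C(C)(C)C)C[C@]2(C)CCC1=O | intermediate
22 | 8β-(tert-butyldimethylsilyloxy)-6α,12-dihydroxy-4αH,5αH-10-epi-eudesman-3-one (11RS) | C[C@@H]1[C@@H]2[C@@H](O)[C@H](C(C)CO)[C@H](O[Si](C)(C)C(C)(C)C)C[C@]2(C)CCC1=O | intermediate
23 | 6α,12-lactol of 22 (11RS, 12RS) | CC1C(O)O[C@@H]2[C@H]3[C@@H](C)C(=O)CC[C@@]3(C)C[C@@H](O[Si](C)(C)C(C)(C)C)[C@@H]12 | intermediate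
24 | 8β-(tert-butyldimethylsilyloxy)-3-oxo-4αH,5αH-10-epi-eudesman-6α,12-olide (11RS) | CC1C(=O)O[C@@H]2[C@H]3[C@@H](C)C(=O)CC[C@@]3(C)C[C@@H](O[Si](C)(C)C(C)(C)C)[C@@H]12 | intermediate
25 | 3-(trimethylsilyloxy)-2-ene of 24 | CC1C(=O)O[C@@H]2[C@H]3[C@@H](C)C(O[Si](C)(C)C)=CC[C@@]3(C)C[C@@H](O[Si](C)(C)C(C)(C)C)[C@@H]12 | intermediate
26 | 8β-(tert-butyldimethylsilyloxy)-3-oxo-4αH,5αH-10-epi-eudesm-1-en-6α,12-olide (11RS) | CC1C(=O)O[C@@H]2[C@H]3[C@@H](C)C(=O)C=C[C@@]3(C)C[C@@H](O[Si](C)(C)C(C)(C)C)[C@@H]12 | intermediate
27 | 8β-(tert-butyldimethylsilyloxy)-3-(triethylsilyloxy)-5αH-10-epi-eudesma-1,3-dien-6α,12-olide (11RS) | CC1C(=O)O[C@@H]2[C@H]3C(C)=C(O[Si](CC)(CC)CC)C=C[C@@]3(C)C[C@@H](O[Si](C)(C)C(C)(C)C)[C@@H]12 | intermediate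
28 | 11α-bromo-11β-methyl derivative of 27 | C[C@@]1(Br)C(=O)O[C@@H]2[C@H]3C(C)=C(O[Si](CC)(CC)CC)C=C[C@@]3(C)C[C@@H](O[Si](C)(C)C(C)(C)C)[C@@H]12 | intermediate
29 | 8β-(tert-butyldimethylsilyloxy)-3-(triethylsilyloxy)-5αH-10-epi-eudesma-1,3,11(13)-trien-6α,12-olide | C=C1C(=O)O[C@@H]2[C@H]3C(C)=C(O[Si](CC)(CC)CC)C=C[C@@]3(C)C[C@@H](O[Si](C)(C)C(C)(C)C)[C@@H]12 | intermediate
30 | (1(10)E,2E,4Z)-8β-(tert-butyldimethylsilyloxy)-3-(triethylsilyloxy)germacra-1(10),2,4,11(13)-tetraen-6α,12-olide | C=C1C(=O)O[C@@H]2/C=C(C)\C(O[Si](CC)(CC)CC)=C/C=C(C)/C[C@@H](O[Si](C)(C)C(C)(C)C)[C@@H]12 | intermediate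
31 | (1(10)E,4Z)-8β-(tert-butyldimethylsilyloxy)-3-oxogermacra-1(10),4,11(13)-trien-6α,12-olide | C=C1C(=O)O[C@@H]2/C=C(C)\C(=O)C/C=C(C)/C[C@@H](O[Si](C)(C)C(C)(C)C)[C@@H]12 | intermediate
32 | (1(10)E,4Z)-8β-hydroxy-3-oxogermacra-1(10),4,11(13)-trien-6α,12-olide | C=C1C(=O)O[C@@H]2/C=C(C)\C(=O)C/C=C(C)/C[C@@H](O)[C@@H]12 | intermediate
33 | tert-butyl acrylate | C=CC(=O)OC(C)(C)C | starting material
34 | (tert-butyldimethylsilyloxy)acetaldehyde | O=CCO[Si](C)(C)C(C)(C)C | starting material
35 | tert-butyl 4-(tert-butyldimethylsilyloxy)-3-hydroxy-2-methylidenebutanoate (racemic) | C=C(C(O)CO[Si](C)(C)C(C)(C)C)C(=O)OC(C)(C)C | intermediate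
36 | tert-butyl 3-acetoxy-4-(tert-butyldimethylsilyloxy)-2-methylidenebutanoate (racemic) | C=C(C(OC(C)=O)CO[Si](C)(C)C(C)(C)C)C(=O)OC(C)(C)C | intermediate
37 | tert-butyl (E)-2-(acetoxymethyl)-4-(tert-butyldimethylsilyloxy)but-2-enoate | CC(C)(C)OC(=O)/C(=C/CO[Si](C)(C)C(C)(C)C)COC(C)=O | intermediate
38 | trimethylsilyl (E)-2-(acetoxymethyl)-4-(tert-butyldimethylsilyloxy)but-2-enoate | C[Si](C)(C)OC(=O)/C(=C/CO[Si](C)(C)C(C)(C)C)COC(C)=O | intermediate
39 | (E)-2-(acetoxymethyl)-4-(tert-butyldimethylsilyloxy)but-2-enoic acid | OC(=O)/C(=C/CO[Si](C)(C)C(C)(C)C)COC(C)=O | intermediate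
40 | acetaldehyde | CC=O | starting material
41 | tert-butyl 3-hydroxy-2-methylidenebutanoate (racemic) | C=C(C(C)O)C(=O)OC(C)(C)C | intermediate
42 | tert-butyl (Z)-2-(bromomethyl)but-2-enoate | CC(C)(C)OC(=O)/C(=C/C)CBr | intermediate
43 | tert-butyl (E)-2-({[(E)-2-(acetoxymethyl)-4-(tert-butyldimethylsilyloxy)but-2-enoyl]oxy}methyl)but-2-enoate | CC(C)(C)OC(=O)/C(=C/C)COC(=O)/C(=C/CO[Si](C)(C)C(C)(C)C)COC(C)=O | intermediate
44 | trimethylsilyl ester of 45 | C[Si](C)(C)OC(=O)/C(=C/C)COC(=O)/C(=C/CO[Si](C)(C)C(C)(C)C)COC(C)=O | intermediate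
45 | (E)-2-({[(E)-2-(acetoxymethyl)-4-(tert-butyldimethylsilyloxy)but-2-enoyl]oxy}methyl)but-2-enoic acid | OC(=O)/C(=C/C)COC(=O)/C(=C/CO[Si](C)(C)C(C)(C)C)COC(C)=O | intermediate
46 | acid chloride of 45 | ClC(=O)/C(=C/C)COC(=O)/C(=C/CO[Si](C)(C)C(C)(C)C)COC(C)=O | intermediate
47 | 8β-O-acyl derivative of 32 (acyl from 45) | C=C1C(=O)O[C@@H]2/C=C(C)\C(=O)C/C=C(C)/C[C@@H](OC(=O)/C(=C/C)COC(=O)/C(=C/CO[Si](C)(C)C(C)(C)C)COC(C)=O)[C@@H]12 | intermediate
48 | (3S)-3β-hydroxy compound from 47 | C=C1C(=O)O[C@@H]2/C=C(C)\[C@@H](O)C/C=C(C)/C[C@@H](OC(=O)/C(=C/C)COC(=O)/C(=C/CO[Si](C)(C)C(C)(C)C)COC(C)=O)[C@@H]12 | intermediate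
49 | desilylated diol, 1,10-deoxy precursor of the target | C=C1C(=O)O[C@@H]2/C=C(C)\[C@@H](O)C/C=C(C)/C[C@@H](OC(=O)/C(=C/C)COC(=O)/C(=C/CO)COC(C)=O)[C@@H]12 | intermediate
50 | CNP0193678.1, (1R,3S,6R,7R,8R,10R)-1β,10α-epoxy-3β-hydroxy-8β-acyloxygermacra-4(Z),11(13)-dien-6α,12-olide | C=C1C(=O)O[C@@H]2/C=C(/C)[C@@H](O)C[C@H]3O[C@]3(C)C[C@@H](OC(=O)/C(=C/C)COC(=O)/C(=C/CO)COC(C)=O)[C@@H]12 | target

## Step count and least certain steps

Total: 33 steps (26 on the main chain including the preparation of 8, and 7 for the side-chain acid). Longest linear sequence: 25 steps (steps 1–4, 6–22 and 30–33).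

**Step 20 (key step).** The most likely failure is opening in the other conrotatory sense, if the excited diene does not keep its ground-state helicity. A second risk is loss of 30 by photochemical re-closure, E/Z isomerisation or thermal disrotatory closure on warming, since diene and triene both absorb. Fallback, from 29 back to 30: if the main product is the (1(10)Z,2E,4E)-triene F1, irradiation is continued instead of stopped. F1 should re-close photochemically, again conrotatory, to the two cis-fused dienes, 29 and its 5β-H,10β-methyl diastereomer F2 (as previtamin D re-closes to two provitamin-type dienes). F2 is separated and irradiated on its own; in it C6 and C9 have exchanged their pseudo-axial and pseudo-equatorial roles, so it should open in the complementary sense to 30. The single stereocontrolled opening is thus replaced by a photochemical epimerisation–opening relay.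

**Step 4.** Hydrogen abstraction at the silyloxy-bearing allylic carbon or at the isopropenyl group could compete with oxidation of the ring CH2, and the new β,γ-unsaturated ketone could lose its α-stereocentre by enolisation. Fallback, from 4 back to 5: mCPBA epoxidises the trisubstituted ring alkene anti to the silyloxy group to give the epoxide F3. Sodium phenylselenide opens it at the secondary carbon to give the hydroxy selenide F4. Oxidation with H2O2 and selenoxide elimination away from the hydroxyl give the tertiary allylic alcohol F5. Pyridinium chlorochromate then effects the oxidative 1,3-transposition to 5. The C–H oxidation is replaced by an epoxide-based transposition.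

**Step 15.** Hydrogen could be delivered to the β face (trans fusion), or the allylic C6–O bond could be hydrogenolysed. Fallback, from 21 back to 22 (no new compound: F0): homogeneous hydroxyl-directed hydrogenation with [Ir(cod)(PCy3)(py)]PF6 in CH2Cl2. The 6α-hydroxyl binds the metal and hydrogen is delivered to the α face, so the control element changes from catalyst-surface bias to a directing group.

**Step 19.** If the enolate is brominated from the β face, the bromine is anti to H7 and elimination runs into the ring, which destroys C7. Fallback, from 27 back to 29: the enolate is trapped with PhSeSePh/HMPA to give the 11β-phenylselanyl lactone F6, and oxidation with NaIO4 leads to syn elimination. With selenium trans to H7 only the methyl hydrogens are within reach, so this route is exo-selective for exactly the configuration for which the bromide route is not.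

**Step 31.** Catalyst control could be mismatched with the facial bias of the ten-membered ring, giving the 3R epimer. Fallback, from 31 back to 48: the ketone is reduced before the side chain is attached, with NaBH4/CeCl3, to the C3 alcohol; if this is the 3α (3R) epimer F7, a Mitsunobu reaction with chloroacetic acid inverts it to the 3β-chloroacetate F8 (a 3β alcohol would simply be chloroacetylated). HF·pyridine frees the 8β-hydroxyl to give F9. Acylation with 46 gives F10, and thiourea/NaHCO3 removes the chloroacetyl group selectively to give 48. The chloroacetate serves as the C3 protecting group, and the phosphine never meets the allylic esters of the side chain.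

**Step 33.** Attack on the other face of C1=C10 (second ring conformer) or hydroxyl-directed epoxidation of C4=C5 could erode selectivity. Fallback, from 49 back to 50 (no new compound: F0): Shi epoxidation with the D-fructose-derived ketone and Oxone near neutral pH. The dioxirane is chiral, so the face is chosen by the reagent and not by the ring, and the (R,R) sense usual for trans and trisubstituted alkenes matches C1/C10.

## Further compounds

F1 | step 20 | (1(10)Z,2E,4E)-8β-(tert-butyldimethylsilyloxy)-3-(triethylsilyloxy)germacra-1(10),2,4,11(13)-tetraen-6α,12-olide | C=C1C(=O)O[C@@H]2/C=C(C)/C(O[Si](CC)(CC)CC)=C\C=C(C)/C[C@@H](O[Si](C)(C)C(C)(C)C)[C@@H]12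
F2 | step 20 | 8β-(tert-butyldimethylsilyloxy)-3-(triethylsilyloxy)-5βH-eudesma-1,3,11(13)-trien-6α,12-olide (5β-H,10β-methyl cis-fused diastereomer of 29) | C=C1C(=O)O[C@@H]2[C@@H]3C(C)=C(O[Si](CC)(CC)CC)C=C[C@]3(C)C[C@@H](O[Si](C)(C)C(C)(C)C)[C@@H]12
F3 | step 4 | epoxide of the ring alkene of 4, oxirane anti to the silyloxy group | CC[Si](CC)(CC)O[C@H]1C[C@H](C(C)=C)C[C@@H]2O[C@]12C
F4 | step 4 | trans-hydroxy selenide from F3 (phenylselanyl on the secondary carbon, tertiary hydroxyl) | CC[Si](CC)(CC)O[C@H]1C[C@H](C(C)=C)C[C@@H]([Se]c2ccccc2)[C@]1(C)O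
F5 | step 4 | tertiary allylic alcohol, 1-methyl-4-(prop-1-en-2-yl)-6-(triethylsilyloxy)cyclohex-2-en-1-ol | CC[Si](CC)(CC)O[C@H]1C[C@H](C(C)=C)C=C[C@]1(C)O
F0 | step 15 | none | none
F6 | step 19 | 11α-methyl-11β-(phenylselanyl) derivative of 27 | C[C@]1([Se]c2ccccc2)C(=O)O[C@@H]2[C@H]3C(C)=C(O[Si](CC)(CC)CC)C=C[C@@]3(C)C[C@@H](O[Si](C)(C)C(C)(C)C)[C@@H]12
F7 | step 31 | (1(10)E,4Z)-8β-(tert-butyldimethylsilyloxy)-3α-hydroxygermacra-1(10),4,11(13)-trien-6α,12-olide (3R) | C=C1C(=O)O[C@@H]2/C=C(C)\[C@H](O)C/C=C(C)/C[C@@H](O[Si](C)(C)C(C)(C)C)[C@@H]12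
F8 | step 31 | 3β-chloroacetate (3S) of the 8β-silyl ether | C=C1C(=O)O[C@@H]2/C=C(C)\[C@@H](OC(=O)CCl)C/C=C(C)/C[C@@H](O[Si](C)(C)C(C)(C)C)[C@@H]12
F9 | step 31 | 3β-(chloroacetoxy)-8β-hydroxygermacra-1(10),4,11(13)-trien-6α,12-olide | C=C1C(=O)O[C@@H]2/C=C(C)\[C@@H](OC(=O)CCl)C/C=C(C)/C[C@@H](O)[C@@H]12
F10 | step 31 | 3-O-chloroacetyl derivative of 48 | C=C1C(=O)O[C@@H]2/C=C(C)\[C@@H](OC(=O)CCl)C/C=C(C)/C[C@@H](OC(=O)/C(=C/C)COC(=O)/C(=C/CO[Si](C)(C)C(C)(C)C)COC(C)=O)[C@@H]12
F0 | step 33 | none | none
A1 | alternative 1 | methyl (4Z)-1β,10α-epoxy-5-iodo-6-oxo-3β-(tert-butyldimethylsilyloxy)-8β-(4-methoxybenzyloxy)-13-nor-5,6-secogermacr-4-en-12-oate | COC(=O)C[C@@H](C=O)[C@H](OCc1ccc(OC)cc1)C[C@@]2(C)O[C@@H]2C[C@H](O[Si](C)(C)C(C)(C)C)/C(C)=C\I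
A2 | alternative 1 | 1β,10α-epoxy-3β-(tert-butyldimethylsilyloxy)-8β-(4-methoxybenzyloxy)-13-norgermacr-4(Z)-en-6α,12-olide | C1C(=O)O[C@@H]2/C=C(/C)[C@@H](O[Si](C)(C)C(C)(C)C)C[C@H]3O[C@]3(C)C[C@@H](OCc4ccc(OC)cc4)[C@@H]12
A3 | alternative 2 | (1(10)E,4Z)-4-iodo-3-oxo-8β-(4-methoxybenzyloxy)-13-nor-3,4-secogermacra-1(10),4-dien-6α,12-olide | I/C(C)=C\[C@H]1OC(=O)C[C@@H]1[C@H](OCc2ccc(OC)cc2)C/C(C)=C/CC=O
A4 | alternative 2 | (1(10)E,4Z)-3β-hydroxy-8β-(4-methoxybenzyloxy)-13-norgermacra-1(10),4-dien-6α,12-olide | C1C(=O)O[C@@H]2/C=C(/C)[C@@H](O)C/C=C(C)/C[C@@H](OCc3ccc(OC)cc3)[C@@H]12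
A5 | alternative 3 | 1-[(E)-2-(benzyldimethylsilyl)ethenyl]-4-(tert-butyldimethylsilyloxy)-3-methyl-6-(prop-1-en-2-yl)cyclohex-2-en-1-ol (alkenyl groups trans) | C=C(C)[C@H]1C[C@H](O[Si](C)(C)C(C)(C)C)C(C)=C[C@]1(O)/C=C/[Si](C)(C)Cc2ccccc2
A6 | alternative 3 | (1(10)E,4Z)-8-(benzyldimethylsilyl)-3-(tert-butyldimethylsilyloxy)-11,12,13-trinorgermacra-1(10),4-dien-6-one | C1[C@H]([Si](C)(C)Cc2ccccc2)C/C(C)=C/C[C@H](O[Si](C)(C)C(C)(C)C)/C(C)=C\C1=O
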